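**Retrosynthetic overview**
1. Numbering (daucane): C1 = fusion C(Me), C2 = C=O, C3 = CH2, C4 = C(OH)(i-Pr), C5 = fusion CH, C6 = CH–O-acyl, C7 = CH2, C8(Me)=C9, C10 = CH2; the C1 methyl is β.
2. Endgame: free the phenol from its acetate. The ester comes from diol 23, where only the secondary 6-OH can acylate because 4-OH is tertiary. Diol 23 comes from bis-silyl ether 22.
3. Key disconnection is C3–C4 of the ring C1–C2–C3–C4–C5. The enabling feature is that C3 is a CH2 between the C2 ketone and the oxygen-bearing C4, and the acyl arm on C1 and the carbinyl arm on C5 are trans-diequatorial on the seven-membered ring. C4–H therefore sits 1,5 to a carbenoid carbon at C3, which is the retron of a C–H insertion that touches neither fusion centre.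
4. Diazoketone 20 comes from one three-component coupling on the achiral dienone 8: an enantioselective conjugate addition of a 1-silylvinyl group (masked acetyl) sets C1, and an anti aldol addition to isobutyraldehyde sets C5 and C4. C6 comes from a chelate-controlled reduction.
5. Ring order: seven-membered ring first (RCM, step 5), five-membered ring last (step 12).

Key step: step 12

Assumption: the ligand enantiomer in step 7 is the one that delivers the vinyl group to the enone face giving (R)-C1; its mirror image would give the antipode.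

Step 1
Reactants: 1 methyl propiolate; 2 allyl bromide
Product: 3 methyl hex-5-en-2-ynoate
Conditions: CuI (10 mol %), K2CO3, Bu4NI (cat.), MeCN, rt
Reagents that add atoms: none
Why: Copper(I)-catalysed allylation of a terminal alkyne (copper acetylide plus allylic halide) should give the skipped enyne under carbonate conditions too mild to move the triple bond.

Step 2
Reactants: 3 methyl hex-5-en-2-ynoate
Product: 4 methyl (2Z)-3-methylhexa-2,5-dienoate
Conditions: Me2CuLi (MeLi, CuI), THF, −78 °C; MeOH quench at −78 °C
Reagents that add atoms: lithium dimethylcuprate (from MeLi and CuI), [Li+].C[Cu-]C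
Why: Carbocupration of a 2-alkynoate is a syn addition, so methyl and copper (then H) end up cis, and a cold protic quench should fix the (Z)-enoate in which the allyl CH2 and the ester are cis, the geometry the ring needs.

Step 3
Reactants: 4 methyl (2Z)-3-methylhexa-2,5-dienoate
Product: 5 (2Z)-N-methoxy-N,3-dimethylhexa-2,5-dienamide
Conditions: MeNH(OMe)·HCl, AlMe3, CH2Cl2, 0 °C to rt
Reagents that add atoms: N,O-dimethylhydroxylamine hydrochloride, CNOC.Cl
Why: Aluminium-amide aminolysis of the ester gives the N-methoxy-N-methylamide without a basic medium that could isomerise the (Z)-alkene or the skipped diene.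

Step 4
Reactants: 5 (2Z)-N-methoxy-N,3-dimethylhexa-2,5-dienamide; 6 2-methylallylmagnesium chloride
Product: 7 (5Z)-2,6-dimethylnona-1,5,8-trien-4-one
Conditions: THF, −78 to −20 °C; cold pH 7 buffer quench
Reagents that add atoms: none
Why: Weinreb ketone synthesis, in which the chelated tetrahedral adduct holds until the cold buffered quench, so one methallyl group adds and the β,γ-unsaturated ketone is released under non-isomerising conditions.

Step 5
Reactants: 7 (5Z)-2,6-dimethylnona-1,5,8-trien-4-one
Product: 8 3,6-dimethylcyclohepta-2,5-dien-1-one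
Conditions: (H2IMes)(PCy3)Cl2Ru=CHPh (5 mol %), 1,4-benzoquinone (10 mol %), CH2Cl2 (5 mM), 40 °C
Reagents that add atoms: none
Why: Ring-closing metathesis joins the mono- and the 1,1-disubstituted terminal alkenes to the trisubstituted C8=C9 bond and closes the seven-membered ring, helped by the catalyst-inert (Z)-enone that already holds both chains cis, while benzoquinone suppresses Ru–H alkene migration.

Step 6
Reactants: 9 benzylchlorodimethylsilane; 10 ethynylmagnesium bromide
Product: 11 benzyl(ethynyl)dimethylsilane
Conditions: THF, 0 °C to rt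
Reagents that add atoms: none
Why: Nucleophilic substitution at silicon by the alkynyl Grignard reagent.

Step 7
Reactants: 8 3,6-dimethylcyclohepta-2,5-dien-1-one; 11 benzyl(ethynyl)dimethylsilane; 12 isobutyraldehyde
Product: 15 (2R,3R)-3-[1-(benzyldimethylsilyl)vinyl]-2-[(1R)-1-hydroxy-2-methylpropyl]-3,6-dimethylcyclohept-5-en-1-one, via vinylalane 13 (not isolated), via aluminium enolate 14 (not isolated)
Conditions: 11, DIBAL-H, hexane/THF, 55 °C; then 8, chiral sulfonate–NHC·Ag complex (2.5 mol %), Cu(OTf)2 (5 mol %), THF, 22 °C; then 12, −78 °C; aq. Rochelle salt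
Reagents that add atoms: diisobutylaluminium hydride, CC(C)C[AlH]CC(C)C (its Al(i-Bu)2 unit stays only in 13 and 14)
Why: NHC–Cu-catalysed enantioselective conjugate addition of a silicon-substituted vinylaluminium to a β-methyl cycloalkenone sets quaternary C1 under catalyst control, and the regiodefined ring (E)-aluminium enolate 14 adds to the aldehyde through a closed chair transition state on the face anti to the bulky silylvinyl group, which sets C5 (trans to that arm) and C4 (anti aldol).

Step 8
Reactants: 15 the β-hydroxy ketone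
Product: 16 (1S,2S,3R)-3-[1-(benzyldimethylsilyl)vinyl]-2-[(1R)-1-hydroxy-2-methylpropyl]-3,6-dimethylcyclohept-5-en-1-ol
Conditions: Et2BOMe, THF/MeOH, −78 °C; NaBH4; AcOH, then MeOH co-evaporation
Reagents that add atoms: none
Why: Narasaka–Prasad reduction, in which external hydride attacks the six-membered boron chelate axially and should give the 1,3-syn diol, that is the equatorial 6-OH (6S in daucane numbering), and reducing the ketone directly after step 7 also ends the risk of C8=C9 moving into conjugation.

Step 9
Reactants: 16 the syn-1,3-diol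
Product: 17 bis(tert-butyldimethylsilyl) ether of 16
Conditions: TBSOTf (2.5 equiv), 2,6-lutidine, CH2Cl2, 0 °C to rt
Reagents that add atoms: tert-butyldimethylsilyl triflate, CC(C)(C)[Si](C)(C)OS(=O)(=O)C(F)(F)F
Why: Silyl triflate/lutidine silylates even the hindered 4-OH, the two bulky 1,3-syn silyl ethers avoid each other and so favour the C4–C5 rotamer needed in step 12, and a silyl ether activates the adjacent C–H while resisting ylide formation.

Step 10
Reactants: 17 the bis-TBS ether
Product: 18 bis-TBS ether of (1S,2S,3R)-3-acetyl-2-[(1R)-1-hydroxy-2-methylpropyl]-3,6-dimethylcyclohept-5-en-1-ol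
Conditions: TBAF (1.5 equiv), THF, 0 °C, 10 min; then H2O2, KHCO3, MeOH, rt
Reagents that add atoms: hydrogen peroxide, OO
Why: Tamao–Fleming oxidation of a 1,1-disubstituted vinylsilane, in which fluoride removes the benzyl group within minutes (the hindered secondary TBS ethers should outlast this), peroxide turns C–Si into C–O, the enol tautomerises to the methyl ketone, and the unactivated C8=C9 alkene is inert to basic H2O2.

Step 11
Reactants: 18 the methyl ketone
Product: 20 bis-TBS ether of (1S,2S,3R)-3-(2-diazoacetyl)-2-[(1R)-1-hydroxy-2-methylpropyl]-3,6-dimethylcyclohept-5-en-1-ol, via trifluoroacetyl ketone 19 (not isolated)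
Conditions: LiHMDS, THF, −78 °C; CF3CO2CH2CF3; then MsN3, Et3N, H2O, MeCN, rt
Reagents that add atoms: methanesulfonyl azide, CS(=O)(=O)N=[N+]=[N-]; 2,2,2-trifluoroethyl trifluoroacetate, O=C(OCC(F)(F)F)C(F)(F)F (only into 19)
Why: Deacylative (Regitz-type) diazo transfer, in which the methyl group is the only enolisable position, its enolate is trifluoroacetylated for activation, and the sulfonyl azide transfers N2 with loss of the trifluoroacetyl group.

Step 12
Reactants: 20 the diazoketone
Product: 22 (3R,3aS,4S,8aR)-3,4-bis(tert-butyldimethylsilyloxy)-3-isopropyl-6,8a-dimethyl-3,3a,4,5,8,8a-hexahydroazulen-1(2H)-one, via rhodium carbenoid 21 (not isolated)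
Conditions: Rh2(OAc)4 (1 mol %), CH2Cl2, 40 °C, slow addition of 20
Reagents that add atoms: none
Why: Rh2(OAc)4 expels N2 from 20 to give the electrophilic carbenoid 21, whose carbon C3 inserts into C4–H through a concerted, asynchronous three-centre (hydride-transfer-like) transition state; the closest known reaction type is the Rh(II)-catalysed 1,5 C–H insertion of α-diazo ketones to cyclopentanones, including insertion next to ether oxygen to give 3-alkoxycyclopentanones. The ring C1–C2–C3–C4–C5 closes by forming C3–C4 in the usual five-membered (1,5) mode, so neither fusion carbon is touched and the trans C1/C5 relation from step 7 is carried into a trans-fused hydroazulenone, which closures onto a trigonal C1 or C5 would not deliver. C4 becomes the fully substituted carbinol carbon with retention, so the (4R) centre of the anti aldol unit turns directly into the 4β-oxygen/4α-isopropyl centre of the target. Selectivity is needed against C6–H, the i-Pr methine, cyclopropanation of C8=C9 and oxonium ylide formation: in the all-equatorial chair of 20 the acyl arm on C1 is anti to C6 and to C9 and H-6 lies on the β face opposite to the α acyl arm, which puts C6–H and the alkene out of reach; the C4–C5 rotamer with i-Pr anti to C1 leaves H-4 as the group facing the carbenoid; the silyloxy group makes this methine the most hydridic C–H; the i-Pr methine would need a six-membered transition state; and the bulky, weakly basic O–TBS oxygens resist ylide formation. No acid or base is present, so the β-silyloxy ketone cannot eliminate or cleave by retro-aldol.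

Step 13
Reactants: 22 the bicyclic bis-silyl ether
Product: 23 (3R,3aS,4S,8aR)-3,4-dihydroxy-3-isopropyl-6,8a-dimethyl-3,3a,4,5,8,8a-hexahydroazulen-1(2H)-one
Conditions: HF·pyridine, pyridine/THF, 0 °C to rt
Reagents that add atoms: none
Why: Buffered acidic fluoride cleaves both Si–O bonds without the basic conditions that would trigger retro-aldol cleavage or E1cB loss of the 4-oxygen.

Step 14
Reactants: 23 the diol; 24 4-acetoxybenzoic acid
Product: 25 (3R,3aS,4S,8aR)-3-hydroxy-3-isopropyl-6,8a-dimethyl-1-oxo-1,2,3,3a,4,5,8,8a-octahydroazulen-4-yl 4-acetoxybenzoate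
Conditions: DCC, DMAP, CH2Cl2, rt
Reagents that add atoms: none
Why: Steglich esterification acylates only the secondary equatorial 6-OH because the 4-OH is tertiary and flanked by i-Pr, and C6 keeps its configuration since its C–O bond is not touched.

Step 15
Reactants: 25 the acetate-protected ester
Product: 26 (3R,3aS,4S,8aR)-3-hydroxy-3-isopropyl-6,8a-dimethyl-1-oxo-1,2,3,3a,4,5,8,8a-octahydroazulen-4-yl 4-hydroxybenzoate (target)
Conditions: pyrrolidine (2 equiv), CH2Cl2, 0 °C to rt
Reagents that add atoms: none
Why: Aminolysis of the activated aryl acetate is far faster than attack on the hindered secondary benzoate, so the phenol is freed without touching the ester, the hindered ketone or the tertiary alcohol.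

**Compound list**
1 | methyl propiolate | C#CC(=O)OC | starting material
2 | allyl bromide | C=CCBr | starting material
3 | methyl hex-5-en-2-ynoate | C=CCC#CC(=O)OC | intermediate
4 | methyl (2Z)-3-methylhexa-2,5-dienoate | C=CC/C(C)=C\C(=O)OC | intermediate
5 | (2Z)-N-methoxy-N,3-dimethylhexa-2,5-dienamide | C=CC/C(C)=C\C(=O)N(C)OC | intermediate
6 | 2-methylallylmagnesium chloride | C=C(C)C[Mg]Cl | starting material
7 | (5Z)-2,6-dimethylnona-1,5,8-trien-4-one | C=C(C)CC(=O)/C=C(C)\CC=C | intermediate
8 | 3,6-dimethylcyclohepta-2,5-dien-1-one | CC1=CC(=O)CC(C)=CC1 | intermediate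
9 | benzylchlorodimethylsilane | C[Si](C)(Cl)Cc1ccccc1 | starting material
10 | ethynylmagnesium bromide | C#C[Mg]Br | starting material
11 | benzyl(ethynyl)dimethylsilane | C#C[Si](C)(C)Cc1ccccc1 | intermediate
12 | isobutyraldehyde | CC(C)C=O | starting material
13 | [1-(benzyldimethylsilyl)vinyl]diisobutylaluminium | C=C([Si](C)(C)Cc1ccccc1)[Al](CC(C)C)CC(C)C | intermediate
14 | diisobutylaluminium enolate of (3R)-3-[1-(benzyldimethylsilyl)vinyl]-3,6-dimethylcyclohept-5-en-1-one (C5=C6 enolate) | CC1=CC[C@@](C)(C(=C)[Si](C)(C)Cc2ccccc2)C=C(O[Al](CC(C)C)CC(C)C)C1 | intermediate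
15 | (2R,3R)-3-[1-(benzyldimethylsilyl)vinyl]-2-[(1R)-1-hydroxy-2-methylpropyl]-3,6-dimethylcyclohept-5-en-1-one | CC1=CC[C@@](C)(C(=C)[Si](C)(C)Cc2ccccc2)[C@H]([C@H](O)C(C)C)C(=O)C1 | intermediate
16 | (1S,2S,3R)-3-[1-(benzyldimethylsilyl)vinyl]-2-[(1R)-1-hydroxy-2-methylpropyl]-3,6-dimethylcyclohept-5-en-1-ol | CC1=CC[C@@](C)(C(=C)[Si](C)(C)Cc2ccccc2)[C@H]([C@H](O)C(C)C)[C@@H](O)C1 | intermediate
17 | bis-TBS ether of 16 | CC1=CC[C@@](C)(C(=C)[Si](C)(C)Cc2ccccc2)[C@H]([C@H](O[Si](C)(C)C(C)(C)C)C(C)C)[C@@H](O[Si](C)(C)C(C)(C)C)C1 | intermediate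
18 | methyl ketone (3-acetyl analogue of 17) | CC1=CC[C@@](C)(C(C)=O)[C@H]([C@H](O[Si](C)(C)C(C)(C)C)C(C)C)[C@@H](O[Si](C)(C)C(C)(C)C)C1 | intermediate
19 | trifluoroacetylated methyl ketone (1,3-diketone) | CC1=CC[C@@](C)(C(=O)CC(=O)C(F)(F)F)[C@H]([C@H](O[Si](C)(C)C(C)(C)C)C(C)C)[C@@H](O[Si](C)(C)C(C)(C)C)C1 | intermediate
20 | diazoketone (3-(2-diazoacetyl) analogue of 18) | CC1=CC[C@@](C)(C(=O)C=[N+]=[N-])[C@H]([C@H](O[Si](C)(C)C(C)(C)C)C(C)C)[C@@H](O[Si](C)(C)C(C)(C)C)C1 | intermediate
21 | rhodium carbenoid of 20 (second Rh and acetate ligands omitted) | CC1=CC[C@@](C)(C(=O)C=[Rh])[C@H]([C@H](O[Si](C)(C)C(C)(C)C)C(C)C)[C@@H](O[Si](C)(C)C(C)(C)C)C1 | intermediate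
22 | (3R,3aS,4S,8aR)-3,4-bis(TBSO)-3-isopropyl-6,8a-dimethyl-3,3a,4,5,8,8a-hexahydroazulen-1(2H)-one | CC1=CC[C@@]2(C)C(=O)C[C@@](O[Si](C)(C)C(C)(C)C)(C(C)C)[C@@H]2[C@@H](O[Si](C)(C)C(C)(C)C)C1 | intermediate
23 | (3R,3aS,4S,8aR)-3,4-dihydroxy-3-isopropyl-6,8a-dimethyl-3,3a,4,5,8,8a-hexahydroazulen-1(2H)-one | CC1=CC[C@@]2(C)C(=O)C[C@@](O)(C(C)C)[C@@H]2[C@@H](O)C1 | intermediate
24 | 4-acetoxybenzoic acid | CC(=O)Oc1ccc(cc1)C(=O)O | starting material
25 | 4-acetoxybenzoate of 23 at the 6-OH (azulene C4) | CC1=CC[C@@]2(C)C(=O)C[C@@](O)(C(C)C)[C@@H]2[C@@H](OC(=O)c2ccc(OC(C)=O)cc2)C1 | intermediate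
26 | CNP0238517.1 | CC1=CC[C@@]2(C)C(=O)C[C@@](O)(C(C)C)[C@@H]2[C@@H](OC(=O)c2ccc(O)cc2)C1 | target

**Totals and risks**

Total step count: 15. Longest linear sequence: 14 (steps 1–5 and 7–15).

Steps most likely to fail:

(i) Step 12. The carbenoid may be diverted from C4–H insertion into oxonium ylide formation, cyclopropanation of C8=C9 through a minor ring conformer, or Wolff rearrangement. The crowded methine may also react too slowly. The fallback closes the same C3–C4 bond by an intramolecular aldol addition and sets out from diol 16. TBSCl/imidazole silylates only the less hindered 6-OH to give the mono-TBS ether F1. Periodinane (DMP) oxidation gives the isopropyl ketone F2, and Tamao–Fleming oxidation as in step 10 gives the 1,4-diketone F3. LiHMDS at −78 °C forms the methyl-ketone enolate, which adds to the C4 ketone with i-Pr turning to the open α face to give the aldol F4. HF·pyridine then comes back to the route at diol 23.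

(ii) Step 7. The aldol addition at the neopentyl enolate carbon may be slow or reversible. The aldehyde may be consumed by β-hydride transfer from i-Bu–Al species, and facial or simple diastereoselectivity may erode. The fallback separates the two events and sets out from 8 and 11. After the same conjugate addition the enolate is trapped with Et3SiOTf as the triethylsilyl enol ether F5. A Lewis-acid (BF3·OEt2, −78 °C) Mukaiyama aldol addition to 12 through an open, irreversible transition state comes back to the route at 15.

(iii) Step 8. There may be poor facial selectivity, because the axial hydride approach demanded by the boron chelate runs syn to the axial C1 methyl and attack from the opposite face may leak in. The fallback replaces kinetic hydride delivery by an electron-transfer reduction under thermodynamic control and sets out from 15. TESOTf/2,6-lutidine gives the 4-O-TES ketone F6, and SmI2/H2O/Et3N reduces the ketyl to the more stable equatorial alcohol F7. PPTS/MeOH removes the TES group and comes back to the route at 16.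

**Further compounds**
F1 | step 12 | 6-O-TBS ether of diol 16 | CC1=CC[C@@](C)(C(=C)[Si](C)(C)Cc2ccccc2)[C@H]([C@H](O)C(C)C)[C@@H](O[Si](C)(C)C(C)(C)C)C1
F2 | step 12 | isopropyl ketone from F1 (C4 ketone) | CC1=CC[C@@](C)(C(=C)[Si](C)(C)Cc2ccccc2)[C@H](C(=O)C(C)C)[C@@H](O[Si](C)(C)C(C)(C)C)C1
F3 | step 12 | 1,4-diketone (C2 acetyl, C4 isobutyryl, 6-OTBS) | CC1=CC[C@@](C)(C(C)=O)[C@H](C(=O)C(C)C)[C@@H](O[Si](C)(C)C(C)(C)C)C1
F4 | step 12 | 6-O-TBS ether of diol 23 | CC1=CC[C@@]2(C)C(=O)C[C@@](O)(C(C)C)[C@@H]2[C@@H](O[Si](C)(C)C(C)(C)C)C1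
F5 | step 7 | triethylsilyl enol ether of the conjugate adduct | CC1=CC[C@@](C)(C(=C)[Si](C)(C)Cc2ccccc2)C=C(O[Si](CC)(CC)CC)C1
F6 | step 8 | 4-O-TES ether of 15 | CC1=CC[C@@](C)(C(=C)[Si](C)(C)Cc2ccccc2)[C@H]([C@H](O[Si](CC)(CC)CC)C(C)C)C(=O)C1
F7 | step 8 | 4-O-TES ether of 16 | CC1=CC[C@@](C)(C(=C)[Si](C)(C)Cc2ccccc2)[C@H]([C@H](O[Si](CC)(CC)CC)C(C)C)[C@@H](O)C1
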